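The retrosynthesis cuts four bonds. They are the C11–O(aryl) ether bond, the C13–O bond (traced back through C13–Si to a plain C13 methyl), the C14–O bond of the chiral-pool diol, and the C11=C side-chain alkene of dehydrated andrographolide.
Rings A and B are never built, because they arrive as the trans-decalin of andrographolide (1). The side chain is cut back to C11, C14 is deoxygenated and the ring-B alkene is moved to C7=C8. A temporary O3–Si–C13 oxasilolane is then closed on ring A and oxidised, and the coumarin is joined last.
The enabling feature lies in ring A (C1–C5, C10). The equatorial oxygen on C3 is gauche to both methyl groups on C4, but axial C14 is held in a 1,3-diaxial contact with the axial C15 methyl on C10. The five-membered ring O3–Si–C13–C4–C3 therefore fits only on equatorial C13.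
C3, C5, C9 and C10 are carried unchanged from 1. C4 is first made achiral (gem-dimethyl) and is set again in the key step under substrate control.

Key step: step 9

Remark on numbering and one assumption: drimane numbering is used for the decalin. C11 sits on C9, C12 on C8, C13 is the equatorial and C14 the axial carbon on C4, and C15 is the methyl on C10. These correspond to labdane C11, C17, C18, C19 and C20, and the trivial names of 1–3 keep their labdane locants. The target SMILES is read as (3R,4S,5S,9R,10R), with 3-OH, C13H2OH and C11 all equatorial. This is the decalin of natural andrographolide except at C4. TBS = tert-butyldimethylsilyl, Ts = p-toluenesulfonyl.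

Step 1
Reactants: 1 andrographolide
Product: 2 14-deoxy-11,12-didehydroandrographolide (E-alkene from C11 into a butenolide; equatorial 3-OH, axial C14H2OH, C8=C12 methylene)
Conditions: activated Al2O3, pyridine, reflux
Reagents that add atoms: none
Why: Base-mediated vinylogous 1,4-dehydration, in which the gamma proton on C11 of the alkylidene lactone is removed and the allylic lactone hydroxyl leaves, should place an E-alkene directly on C9 without touching any ring stereocentre.

Step 2
Reactants: 2 14-deoxy-11,12-didehydroandrographolide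
Product: 3 19-O-tosyl-14-deoxy-11,12-didehydroandrographolide (tosylate on axial C14, free equatorial 3-OH)
Conditions: TsCl (1.2 equiv), pyridine, 0 °C to rt
Reagents that add atoms: p-toluenesulfonyl chloride, Cc1ccc(cc1)S(=O)(=O)Cl
Why: Sterically controlled sulfonylation should pick the primary C14 hydroxyl over the secondary C3 hydroxyl next to quaternary C4, the same preference that governs silylation, tritylation and acylation of this 1,3-diol.

Step 3
Reactants: 3 19-O-tosyl-14-deoxy-11,12-didehydroandrographolide
Product: 4 (3R,4R,5S,9R,10R)-3-hydroxy-14-tosyloxydrim-8(12)-en-11-al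
Conditions: K2OsO4·2H2O (2 mol %), NaIO4 (2.1 equiv), 2,6-lutidine, dioxane/H2O (3:1), 0 °C to rt
Reagents that add atoms: sodium periodate, [Na+].[O-]I(=O)(=O)=O (aldehyde oxygen, passed on through OsO4)
Why: In this Lemieux–Johnson oxidation (osmylation, then periodate glycol cleavage) the E-disubstituted diene terminus should be osmylated ahead of the ring methylene, which in labd-8(17)-enes outlasts side-chain alkenes towards OsO4 and KMnO4, while the limited oxidant and the lutidine buffer keep C9 equatorial and the alkene out of conjugation.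

Step 4
Reactants: 4 (3R,4R,5S,9R,10R)-3-hydroxy-14-tosyloxydrim-8(12)-en-11-al
Product: 5 (3R,4R,5S,9R,10R)-14-tosyloxydrim-8(12)-ene-3,11-diol
Conditions: NaBH4, MeOH/CH2Cl2, −10 °C
Reagents that add atoms: none
Why: Borohydride 1,2-reduction removes the enolisable beta,gamma-unsaturated aldehyde at once, so that C9 cannot epimerise, and it leaves the neopentyl sulfonate and the alkene alone.

Step 5
Reactants: 5 (3R,4R,5S,9R,10R)-14-tosyloxydrim-8(12)-ene-3,11-diol
Product: 7 ent-3β-hydroxyalbicanol [(3R,5S,9R,10R)-drim-8(12)-ene-3,11-diol; gem-dimethyl C4], via axial neopentyl iodide 6 (not isolated)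
Conditions: NaI, Zn dust, DMF, 110 °C; aq NH4Cl
Reagents that add atoms: none
Why: Finkelstein displacement followed by zinc reduction is the classical way to turn an axial C4 sulfonyloxymethyl group of a diterpenoid into a methyl group, and the neutral medium avoids the Grob-type fragmentation or oxetane closure that a C3 alkoxide would start.

Step 6
Reactants: 7 ent-3β-hydroxyalbicanol
Product: 8 11-O-TBS ent-3β-hydroxyalbicanol
Conditions: TBSCl (1.1 equiv), imidazole, CH2Cl2, 0 °C
Reagents that add atoms: tert-butyldimethylsilyl chloride, CC(C)(C)[Si](C)(C)Cl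
Why: Selective silyl ether formation should occur at the primary C11 hydroxyl, because the equatorial C3 hydroxyl is secondary and flanked by the gem-dimethyl carbon.

Step 7
Reactants: 8 11-O-TBS ent-3β-hydroxyalbicanol
Product: 9 11-O-TBS ent-3β-hydroxydrimenol [(3R,5S,9R,10R)-11-(tert-butyldimethylsilyloxy)drim-7-en-3-ol]
Conditions: Co(tBu4-salen)Cl (5 mol %; tBu4-salen = N,N'-bis(3,5-di-tert-butylsalicylidene)ethane-1,2-diaminate), PhSiH3 (10 mol %), degassed benzene, rt
Reagents that add atoms: none
Why: In this cobalt-hydride hydrogen-atom-transfer (MHAT) alkene isomerisation a hydrogen atom adds to the open C12 methylene to give the tertiary C8 radical, cobalt takes a hydrogen back from the accessible C7 methylene and not from the C9 methine buried between C10, C15 and the silyloxymethyl group, and the trisubstituted product re-enters the cycle much more slowly, so C9 should keep its configuration.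

Step 8
Reactants: 9 11-O-TBS ent-3β-hydroxydrimenol; 10 diethylsilane
Product: 11 (3R,5S,9R,10R)-3-(diethylsilyloxy)-11-(tert-butyldimethylsilyloxy)drim-7-ene (3-O-SiHEt2 ether, used crude)
Conditions: [Ir(cod)OMe]2 (0.5 mol %), THF, rt; volatiles removed in vacuo
Reagents that add atoms: none
Why: Iridium-catalysed dehydrogenative O-silylation of an alcohol with a dihydrosilane stops at the monoalkoxysilane on this hindered carbinol, and evaporating the excess silane leaves no free Si–H reagent for the alkene in the next step.

Step 9
Reactants: 11 3-O-diethylhydrosilyl ether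
Product: 12 (3R,4R,5S,9R,10R)-C3,C13-bridged 2,2-diethyl-1,2-oxasilolane (ring O3–Si–C13–C4–C3 trans-fused to ring A; axial C14 methyl kept; 11-OTBS; C7=C8 alkene)
Conditions: [Ir(cod)OMe]2 (2 mol %), 3,4,7,8-tetramethyl-1,10-phenanthroline (5 mol %), norbornene (1.2 equiv), THF, 100 °C, sealed tube
Reagents that add atoms: none
Why: The Si–H bond of 11 adds to the phenanthroline-bound iridium centre, norbornene is hydrogenated to clear the hydride ligands, and the tethered iridium silyl then breaks a primary C–H bond on the third carbon from O3 to give a six-membered metallacycle (Ir, Si, O3, C3, C4, C13). The closest known reaction type is this very process, the hydroxyl-directed iridium-catalysed gamma-C(sp3)–H silylation of (hydrido)silyl ethers, which has been applied to equatorial 3-hydroxy-4,4-dimethyl terpenoids that carry a trisubstituted ring alkene. The 1,2-oxasilolane closes by C13–Si reductive elimination from that metallacycle (contraction from six to five ring members) and ends up trans-fused to ring A through the two equatorial bonds C3–O and C4–C13. C4 becomes a stereocentre through the choice between its two diastereotopic methyl groups, and this choice is under substrate control, because a metal on axial C14 would have to sit beside the axial C15 methyl and the axial hydrogens on C2 and C6, whereas equatorial C13 points into free space. Among the other gamma positions, the C1 methylene and the C5 methine are passed over because this catalyst strongly prefers primary C–H bonds. The C7=C8 alkene is trisubstituted and out of reach of the tether, the TBS ether has no Si–H bond and the free silane is gone, so hydrosilylation should not compete.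

Step 10
Reactants: 12 C3,C13-bridged oxasilolane
Product: 13 (3R,4S,5S,9R,10R)-11-(tert-butyldimethylsilyloxy)drim-7-ene-3,13-diol
Conditions: 30% aq H2O2, KHCO3, THF/MeOH (1:1), 50 °C
Reagents that add atoms: hydrogen peroxide, OO
Why: In the Tamao–Fleming oxidation, peroxide adds to the alkoxy-activated silicon and C13 migrates from Si to O without touching C4, while the unactivated alkene and the bulky TBS ether are inert to buffered peroxide.

Step 11
Reactants: 13 11-O-TBS drim-7-ene-3,13-diol
Product: 14 3,13-O-isopropylidene acetal of 13 (1,3-dioxane trans-fused to ring A)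
Conditions: 2,2-dimethoxypropane, PPTS (cat.), CH2Cl2, rt
Reagents that add atoms: 2,2-dimethoxypropane, COC(C)(C)OC
Why: Acid-catalysed transketalisation of a diequatorial 1,3-diol gives a strain-free chair dioxane under conditions too mild to disturb the TBS ether.

Step 12
Reactants: 14 3,13-acetonide 11-TBS ether
Product: 15 (3R,4S,5S,9R,10R)-3,13-(isopropylidenedioxy)drim-7-en-11-ol
Conditions: TBAF, THF, rt
Reagents that add atoms: none
Why: Fluoride-induced desilylation frees only the C11 hydroxyl, since the acetonide and the alkene do not react with fluoride.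

Step 13
Reactants: 15 3,13-(isopropylidenedioxy)drim-7-en-11-ol; 16 umbelliferone (7-hydroxycoumarin)
Product: 17 7-O-[(3R,4S,5S,9R,10R)-3,13-(isopropylidenedioxy)drim-7-en-11-yl]umbelliferone
Conditions: PPh3, DIAD, THF, 0 °C to 40 °C
Reagents that add atoms: none
Why: In the Mitsunobu etherification the only free hydroxyl is activated as an oxyphosphonium ion and displaced by the acidic phenol in an SN2 step at the non-stereogenic C11, and the reducible coumarin enters only after all silane and peroxide chemistry is finished.

Step 14
Reactants: 17 coumarin ether acetonide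
Product: 18 target, 7-{[(1R,4aS,5S,6R,8aR)-6-hydroxy-5-(hydroxymethyl)-2,5,8a-trimethyl-1,4,4a,5,6,7,8,8a-octahydronaphthalen-1-yl]methoxy}-2H-chromen-2-one
Conditions: AcOH/H2O (4:1), 40 °C
Reagents that add atoms: none
Why: Mild acid hydrolysis of the acetonide releases the 3,13-diol and is too weak to protonate the trisubstituted alkene, cleave the alkyl aryl ether or open the lactone.

Compound list
1 | andrographolide | C[C@@]12CC[C@H]([C@@]([C@H]1CCC(=C)[C@H]2C/C=C/3\[C@@H](COC3=O)O)(C)CO)O | starting material
2 | 14-deoxy-11,12-didehydroandrographolide | C=C1CC[C@@H]2[C@](C)(CO)[C@H](O)CC[C@@]2(C)[C@@H]1/C=C/C3=CCOC3=O | intermediate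
3 | 19-O-tosyl-14-deoxy-11,12-didehydroandrographolide | C=C1CC[C@@H]2[C@](C)(COS(=O)(=O)c3ccc(C)cc3)[C@H](O)CC[C@@]2(C)[C@@H]1/C=C/C4=CCOC4=O | intermediate
4 | 3-hydroxy-14-tosyloxydrim-8(12)-en-11-al | C=C1CC[C@@H]2[C@](C)(COS(=O)(=O)c3ccc(C)cc3)[C@H](O)CC[C@@]2(C)[C@@H]1C=O | intermediate
5 | 14-tosyloxydrim-8(12)-ene-3,11-diol | C=C1CC[C@@H]2[C@](C)(COS(=O)(=O)c3ccc(C)cc3)[C@H](O)CC[C@@]2(C)[C@@H]1CO | intermediate
6 | 14-iododrim-8(12)-ene-3,11-diol (axial CH2I, not isolated) | C=C1CC[C@@H]2[C@](C)(CI)[C@H](O)CC[C@@]2(C)[C@@H]1CO | intermediate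
7 | ent-3β-hydroxyalbicanol | C=C1CC[C@@H]2C(C)(C)[C@H](O)CC[C@@]2(C)[C@@H]1CO | intermediate
8 | 11-O-TBS ent-3β-hydroxyalbicanol | C=C1CC[C@@H]2C(C)(C)[C@H](O)CC[C@@]2(C)[C@@H]1CO[Si](C)(C)C(C)(C)C | intermediate
9 | 11-O-TBS ent-3β-hydroxydrimenol | CC1=CC[C@@H]2C(C)(C)[C@H](O)CC[C@@]2(C)[C@@H]1CO[Si](C)(C)C(C)(C)C | intermediate
10 | diethylsilane | CC[SiH2]CC | starting material
11 | 3-O-diethylhydrosilyl 11-O-TBS ent-3β-hydroxydrimenol | CC1=CC[C@@H]2C(C)(C)[C@H](O[SiH](CC)CC)CC[C@@]2(C)[C@@H]1CO[Si](C)(C)C(C)(C)C | intermediate
12 | C3,C13-bridged 2,2-diethyl-1,2-oxasilolane | CC1=CC[C@@H]2[C@@]3(C)C[Si](CC)(CC)O[C@@H]3CC[C@@]2(C)[C@@H]1CO[Si](C)(C)C(C)(C)C | intermediate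
13 | 11-O-TBS drim-7-ene-3,13-diol (ent series, equatorial C13H2OH) | CC1=CC[C@@H]2[C@@](C)(CO)[C@H](O)CC[C@@]2(C)[C@@H]1CO[Si](C)(C)C(C)(C)C | intermediate
14 | 3,13-acetonide of 13 | CC1=CC[C@@H]2[C@@]3(C)COC(C)(C)O[C@@H]3CC[C@@]2(C)[C@@H]1CO[Si](C)(C)C(C)(C)C | intermediate
15 | 3,13-(isopropylidenedioxy)drim-7-en-11-ol | CC1=CC[C@@H]2[C@@]3(C)COC(C)(C)O[C@@H]3CC[C@@]2(C)[C@@H]1CO | intermediate
16 | umbelliferone | Oc1ccc2ccc(=O)oc2c1 | starting material
17 | coumarin ether acetonide | CC1=CC[C@@H]2[C@@]3(C)COC(C)(C)O[C@@H]3CC[C@@]2(C)[C@@H]1COc4ccc5ccc(=O)oc5c4 | intermediate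
18 | CNP0298598.3 | CC1=CC[C@@H]2[C@@](C)(CO)[C@H](O)CC[C@@]2(C)[C@@H]1COc1ccc2ccc(=O)oc2c1 | target

Total step count: 14. Longest linear sequence: 14 steps (1 to 18).

Steps most likely to fail

Step 3. The osmylation may lose site selectivity, with the ring methylene reacting alongside the side-chain alkene. The beta,gamma-unsaturated aldehyde may also drift into conjugation on handling.
- The fallback sets out from 3 and comes back at 5. It masks the ring alkene, so the oxidant no longer has to discriminate.
- mCPBA (CH2Cl2, 0 °C) should epoxidise the most nucleophilic alkene, the C8=C12 methylene, from the face opposite C15 to give the 8,12-epoxide F1.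
- Exhaustive ozonolysis (O3, CH2Cl2/MeOH, −78 °C; Me2S) then needs no selectivity and gives the epoxy aldehyde F2.
- NaBH4 in MeOH gives the epoxy alcohol F3.
- Iodohydrin formation with zinc-induced reductive elimination (NaI, Zn, NaOAc, AcOH, rt) restores the methylene group and delivers 5.

Step 7. Positional control may be poor, with hydrogen abstraction at C9 in place of C7, or the reaction may stall before full conversion.
- The fallback sets out from 8 and comes back at 9. It fixes the alkene position by enolate regiochemistry instead of by isomerisation.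
- TESCl and imidazole cap the C3 hydroxyl to give the 3-O-triethylsilyl ether F4.
- Ozonolysis (O3, CH2Cl2, −78 °C; Me2S) removes C12 and gives the 12-nor-8-ketone F5.
- Kinetic deprotonation at the C7 methylene (KHMDS, THF, −78 °C) and trapping with PhNTf2 gives the C7=C8 enol triflate F6.
- Iron-catalysed Kumada-type methylation (MeMgBr, Fe(acac)3, THF/NMP, −20 °C) gives the 3-O-triethylsilyl ether of 9 F7.
- Dilute AcOH in aqueous THF removes the more labile triethylsilyl group and returns 9.

Step 13. The SN2 displacement at the hindered C11 may be sluggish, so elimination or alkylation of the reduced azodicarboxylate could take over.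
- The fallback sets out from 15 and comes back at 17. It forms the aryl–oxygen bond in place of the C11–oxygen bond.
- This is a palladium-catalysed C–O cross-coupling of alcohol 15 with commercial 7-bromocoumarin (Brc1ccc2ccc(=O)oc2c1), using [Pd(allyl)Cl]2, RockPhos and Cs2CO3 in toluene at 90 °C.
- No substitution at carbon is involved, and no new compound arises on this path (F0).

Further compounds
F1 | step 3 | 8,12-epoxide of 3 (epoxide oxygen equatorial on C8, on the face opposite C15) | O1C[C@@]12CC[C@@H]3[C@](C)(COS(=O)(=O)c4ccc(C)cc4)[C@H](O)CC[C@@]3(C)[C@@H]2/C=C/C5=CCOC5=O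
F2 | step 3 | 8,12-epoxy-3-hydroxy-14-tosyloxydriman-11-al | O1C[C@@]12CC[C@@H]3[C@](C)(COS(=O)(=O)c4ccc(C)cc4)[C@H](O)CC[C@@]3(C)[C@@H]2C=O
F3 | step 3 | 8,12-epoxy-14-tosyloxydrimane-3,11-diol | O1C[C@@]12CC[C@@H]3[C@](C)(COS(=O)(=O)c4ccc(C)cc4)[C@H](O)CC[C@@]3(C)[C@@H]2CO
F4 | step 7 | 3-O-triethylsilyl ether of 8 | C=C1CC[C@@H]2C(C)(C)[C@H](O[Si](CC)(CC)CC)CC[C@@]2(C)[C@@H]1CO[Si](C)(C)C(C)(C)C
F5 | step 7 | 3-O-triethylsilyl 11-O-TBS 12-nordriman-8-one | O=C1CC[C@@H]2C(C)(C)[C@H](O[Si](CC)(CC)CC)CC[C@@]2(C)[C@@H]1CO[Si](C)(C)C(C)(C)C
F6 | step 7 | C7=C8 enol triflate of F5 | O=S(=O)(OC1=CC[C@@H]2C(C)(C)[C@H](O[Si](CC)(CC)CC)CC[C@@]2(C)[C@@H]1CO[Si](C)(C)C(C)(C)C)C(F)(F)F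
F7 | step 7 | 3-O-triethylsilyl ether of 9 | CC1=CC[C@@H]2C(C)(C)[C@H](O[Si](CC)(CC)CC)CC[C@@]2(C)[C@@H]1CO[Si](C)(C)C(C)(C)C
F0 | step 13 | none | none
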